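(All constants are those of an exercise; the flask was simulated.)

A charge of 0.0200 equiv of base was the number I started from: while it lasts it takes up the by-product, and the self-feeding step needs free by-product.

    substrate + target → side product (k1 = 17 M⁻¹ min⁻¹, Ea1 = 63.0 kJ mol⁻¹)
    partner + target → over-reaction product (k2 = 3.0 M⁻¹ min⁻¹, Ea2 = 82.0 kJ mol⁻¹)
    substrate + partner → target + by-product (k3 = 0.024 M⁻¹ min⁻¹, Ea3 = 80.0 kJ mol⁻¹)
    base + by-product ⇌ salt, settled at all times (K4 = 2.2 × 10⁶ M⁻¹, ΔH4 = 6.00 kJ mol⁻¹)
    substrate + partner + by-product → target + 2 by-product (k5 = 1400 M⁻² min⁻¹, Ea5 = 44.0 kJ mol⁻¹)
    (constants at 100 °C)

| setting | south-east | west | east | south-west |
|---|---|---|---|---|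
| substrate | 0.032 M | 0.032 M | 0.032 M | 0.032 M |
| partner | 1.10 equiv | 1.10 equiv | 1.10 equiv | 1.10 equiv |
| base | 0.0200 equiv | 0.0200 equiv | 0.0200 equiv | 0.0200 equiv |
| temperature | 100 °C |  | 150 °C | 125 °C |
| time | 10 min | 10 min | 10 min | 10 min |
| remark |  | at 100 °C until 3.0 min, from then on at 150 °C |  |  |

- percentages count the substrate that a species holds: one side product counts as two
- all constants are for 100 °C and move with temperature by the activation energies and enthalpies

- which flask leads in amount of target, in percent of the substrate charged ("all alike" within 1.5 percentage points) (south-east / west / east / south-west / all alike)
- how much target is there at the end, in percent of the substrate charged: south-east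
- how much target is there at the end, in percent of the substrate charged: west
- how much target is there at the end, in percent of the substrate charged: east
- how much target is there at the end, in percent of the substrate charged: south-west

At 100 °C I reckoned 23.7 min for t_b, the base clock, which is the charged base divided by the starting rate of the uncatalysed step, substrate plus partner. It is the induction period of this autocatalysis. Working with x, the fraction of base left at time t, x = 1 − t/t_b, the south-east flask should keep 57.8% of its base at 10 min, so I expected no take-off there.

My first doubt was that the self-feeding step might already run during the wait. When base and salt stand equal, free by-product is 1/K = 4.55 × 10⁻⁷ M, where K is the constant of the base balance, so at 100 °C the self-feeding step then goes at 2.65% of the uncatalysed one. By my reckoning it draws level when x has fallen to about 2.58%, so I kept the clock. My second doubt was that the reactants fall. Each by-product costs one substrate, and the target it comes with can take a second, so at most 0.0400 of the substrate is gone when the base is used, and a rate that keeps 0.960 of its substrate barely moves the clock.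

While the clock runs, target sits at a steady state (its resting level), made by the uncatalysed step and eaten by substrate and partner. This gave 0.130% of the substrate for the south-east flask.

Heat shortens the clock, since the uncatalysed step speeds up 21 times from the coldest flask to the hottest. I therefore gave the east flask a clock of 1.12 min. The west flask, with x = 87.3% at its change by my reckoning, should reach the end of its clock at 3.98 min. The south-west flask lies near the middle in reciprocal temperature, so I took the square root of that factor and got roughly 5.16 min, later than the forecast's about 4 min.

The objection here was that a clock says when target starts to rise, not how much stands at the end. But the activation energy of partner attacking target, 82.0 kJ mol⁻¹, is higher than the 44.0 kJ mol⁻¹ of the self-feeding step, so heat speeds that attack more than it speeds the self-feeding step. The time left after the clock is also shorter in the south-west flask than in the west flask. I therefore put the south-west flask first, without a figure I would defend.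

The forecast named south-west, with 0.13% for south-east, 2% for west, 1% for east and 17% for south-west, saying of the last, “Little decay time remains”.

The flasks gave 0.131% in south-east, 3.37% in west, 1.70% in east and 19.2% in south-west, so south-west led. In the south-east flask the time of 10 min stood short of the clock of 23.7 min, and the unbound base read 58% of its charge against my 57.8%. In the neighbouring flask, the south-east flask with 0.00500 equiv of base and all else held, the clock was 5.92 min, shorter than the same 10 min, and that flask ended with 0.0053% of its base unbound and 17.8% target.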